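**Retrosynthetic overview** (carotenoid numbering; ring A = epoxide ring C1–C6, ring B = ε ring C1′–C6′)

1. The target is the dipalmitate of (3S,5R,6S,3′R,6′R)-5,6-epoxy-5,6-dihydro-β,ε-carotene-3,3′-diol; the last step is the twofold acylation, and the C40 chain is cut at C11=C12 and C11′=C12′ into two C15 aldehydes and a C10 bis-ylide (two Wittig reactions).
2. Ring B aldehyde: from (R)-α-ionone (C6′ from the chiral pool) by C2 chain extension, allylic oxidation at C3′ and a reduction that gives the pseudo-axial 3′-alcohol.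
3. Ring A aldehyde: from the achiral diene ester methyl 2,6,6-trimethylcyclohexa-1,3-diene-1-carboxylate; asymmetric epoxidation of C3=C4 plus palladium/formate hydrogenolysis sets C3, ester reduction and tartrate-controlled epoxidation of C5=C6 set C5 and C6, then C5 chain extension.
4. Key disconnection: the carbocycle of ring A is closed in one pot by forming C2–C3 (photocatalytic C–H addition of a tert-butyl methyl to but-3-yn-2-one) and C5–C6 (intramolecular Horner–Wadsworth–Emmons). Enabling feature: C1 is a quaternary carbon with two methyls next to the C2 methylene, so C2 and the two methyls are the three equivalent methyls of a tert-butyl group on C6; C6 carries C7 and C5 carries a methyl, which map onto a phosphonoacetate carbon and a methyl ketone.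
5. Ring order: ring A carbocycle (step 3), then the oxirane of ring A (step 7); ring B is not built, it comes with (R)-α-ionone.

Key step: step 3

Assumption: (R)-α-ionone of high enantiomeric purity is treated as a purchasable compound; its stereocenter is carried unchanged into C6′.

**Route**

Step 1
Reactants: 1 acetone; 2 trimethyl phosphonoacetate
Product: 3 methyl 2-(dimethoxyphosphoryl)-3-methylbut-2-enoate
Conditions: TiCl4, N-methylmorpholine, THF, 0 °C to 25 °C
Reagents that add atoms: none
Why: Knoevenagel condensation, in which TiCl4/amine activation lets the phosphonoacetate methylene condense even with a ketone to give the tetrasubstituted alkylidene phosphonoacetate; no stereocenter is formed.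

Step 2
Reactants: 3 methyl 2-(dimethoxyphosphoryl)-3-methylbut-2-enoate
Product: 4 methyl 2-(dimethoxyphosphoryl)-3,3-dimethylbutanoate (racemic)
Conditions: MeMgBr, CuI (10 mol %), THF, −30 °C to 0 °C
Reagents that add atoms: methylmagnesium bromide, C[Mg]Br
Why: Copper-catalysed conjugate (1,4-) addition of the methyl Grignard reagent to the doubly activated alkene, as with isopropylidene malonates, creates the tert-butyl group (the future C1, its two methyls and C2); the phosphonate-bearing carbon becomes a racemic stereocenter that is erased again in step 3.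

Step 3
Reactants: 4 methyl 2-(dimethoxyphosphoryl)-3,3-dimethylbutanoate; 5 but-3-yn-2-one
Product: 7 methyl 2,6,6-trimethylcyclohexa-1,3-diene-1-carboxylate, via Z-enone phosphonate 6 (not isolated)
Conditions: 4 (1.5 equiv), (nBu4N)4[W10O32] (2 mol %), MeCN, 390 nm LED, 25 °C, argon; then LiCl, DBU, 25 °C to 50 °C
Reagents that add atoms: none
Why: Proposed new method: the excited decatungstate anion abstracts a hydrogen atom from one of the nine equivalent methyl C–H bonds of the tert-butyl group of 4, the primary radical adds to the terminal alkyne carbon of 5 (C2–C3 bond) and back hydrogen transfer to the vinyl radical gives enone 6, whose phosphonate carbanion (LiCl/DBU) then adds to the methyl ketone and eliminates dimethyl phosphate (C5=C6 bond). The closest known reaction types are decatungstate-photocatalysed hydroalkylation of electron-poor alkenes and alkynes with tert-butyl C–H donors such as pinacolone or pivalonitrile, and Michael/intramolecular Horner–Wadsworth–Emmons cascades that close cyclohexene carboxylates. The six-membered carbocycle closes in a 6-exo-trig addition of the carbanion to the ketone carbonyl, followed by syn elimination from the oxaphosphetane. No stereocenter is left in 7, because the only stereocenter of 4 and 6, the phosphonate carbon, becomes sp2. The step needs site selectivity of the hydrogen abstraction, which the electrophilic oxyl centre of the photocatalyst should secure (the C–H bonds next to phosphoryl/ester and of the O-methyl groups are polarity-mismatched), regioselective radical addition, secured by the unsubstituted alkyne terminus, and the Z enone, secured by anti hydrogen delivery to the linear α-acyl vinyl radical and by E/Z photoequilibration, from which only the Z isomer is drained by ring closure. Because the three methyls are homotopic, every abstraction gives the same C2 and leaves the gem-dimethyl group at C1.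

Step 4
Reactants: 7 methyl 2,6,6-trimethylcyclohexa-1,3-diene-1-carboxylate
Product: 8 methyl (1R,6S)-2,4,4-trimethyl-7-oxabicyclo[4.1.0]hept-2-ene-3-carboxylate (3,4-epoxide in carotenoid numbering)
Conditions: (R,R)-[N,N′-bis(3,5-di-tert-butylsalicylidene)cyclohexane-1,2-diaminato]manganese chloride, C36H52ClMnN2O2, a complex of trivalent manganese (5 mol %), 4-phenylpyridine N-oxide (20 mol %), NaOCl (aq., pH 11), CH2Cl2, 0 °C
Reagents that add atoms: sodium hypochlorite, [Na+].[O-]Cl
Why: Jacobsen–Katsuki epoxidation attacks only the cis-disubstituted, conjugated and electron-richer C3=C4 bond (the tetrasubstituted enoate bond C5=C6 is inert), and the (R,R)-salen ligand should, by analogy with 1,2-dihydronaphthalene and indene, deliver the oxygen to the face that gives C3 (S) and C4 (R).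

Step 5
Reactants: 8 methyl (1R,6S)-2,4,4-trimethyl-7-oxabicyclo[4.1.0]hept-2-ene-3-carboxylate
Product: 9 methyl (4R)-4-hydroxy-2,6,6-trimethylcyclohex-1-ene-1-carboxylate
Conditions: Pd2(dba)3·CHCl3 (2.5 mol %), nBu3P (10 mol %), HCO2H, Et3N, 1,4-dioxane, 25 °C
Reagents that add atoms: none
Why: Palladium-catalysed formate hydrogenolysis of an alkenyl oxirane (Tsuji–Trost-type ionisation of the allylic C4–O bond by zerovalent palladium, then hydride transfer from formate with loss of CO2) should place the hydride at C4, as known for γ,δ-epoxy-α,β-unsaturated esters, so that the enoate stays conjugated and the C3–O stereocenter from step 4 is kept untouched.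

Step 6
Reactants: 9 methyl (4R)-4-hydroxy-2,6,6-trimethylcyclohex-1-ene-1-carboxylate
Product: 10 (1R)-4-(hydroxymethyl)-3,5,5-trimethylcyclohex-3-en-1-ol
Conditions: iBu2AlH (3.5 equiv), CH2Cl2, −78 °C to 0 °C
Reagents that add atoms: none
Why: 1,2-Reduction of the hindered conjugated ester by excess iBu2AlH gives the primary allylic alcohol needed for the directed epoxidation; the carbinol stereocenter is not involved.

Step 7
Reactants: 10 (1R)-4-(hydroxymethyl)-3,5,5-trimethylcyclohex-3-en-1-ol
Product: 11 (1R,4S,6R)-1-(hydroxymethyl)-2,2,6-trimethyl-7-oxabicyclo[4.1.0]heptan-4-ol (epoxide anti to the ring hydroxyl)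
Conditions: Ti(OiPr)4 (1.0 equiv), D-(−)-diethyl tartrate (1.2 equiv), tBuOOH, 4 Å molecular sieves, CH2Cl2, −20 °C
Reagents that add atoms: tert-butyl hydroperoxide, CC(C)(C)OO
Why: Katsuki–Sharpless asymmetric epoxidation, in which the titanium/D-(−)-tartrate complex bound to the primary allylic alcohol delivers the oxygen to the face of C5=C6 anti to the C3 hydroxyl (reagent control, matched with the steric bias of the ring), setting C5 and C6 of the epoxide.

Step 8
Reactants: 11 (1R,4S,6R)-1-(hydroxymethyl)-2,2,6-trimethyl-7-oxabicyclo[4.1.0]heptan-4-ol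
Product: 12 (1S,4S,6R)-4-hydroxy-2,2,6-trimethyl-7-oxabicyclo[4.1.0]heptane-1-carbaldehyde
Conditions: TEMPO (10 mol %), PhI(OAc)2 (1.1 equiv), CH2Cl2, 0 °C to 25 °C
Reagents that add atoms: none
Why: TEMPO/PhI(OAc)2 oxidation (oxoammonium mechanism) is selective for the primary over the secondary alcohol and neutral enough for the epoxide, and the quaternary α-carbon cannot epimerize.

Step 9
Reactants: 12 (1S,4S,6R)-4-hydroxy-2,2,6-trimethyl-7-oxabicyclo[4.1.0]heptane-1-carbaldehyde; 13 diethyl [(2E)-3-cyano-2-methylprop-2-en-1-yl]phosphonate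
Product: 14 (2E,4E)-5-[(1S,4S,6R)-4-hydroxy-2,2,6-trimethyl-7-oxabicyclo[4.1.0]heptan-1-yl]-3-methylpenta-2,4-dienenitrile
Conditions: 13 (2.2 equiv), NaN(SiMe3)2 (2.2 equiv), THF, −78 °C to 0 °C
Reagents that add atoms: none
Why: Horner–Wadsworth–Emmons olefination with the vinylogous cyano phosphonate (the second equivalent of base only deprotonates the hydroxyl) should give the E C7=C8 bond, the 9E isomer being separated from any 9Z isomer by chromatography.

Step 10
Reactants: 14 (2E,4E)-5-[(1S,4S,6R)-4-hydroxy-2,2,6-trimethyl-7-oxabicyclo[4.1.0]heptan-1-yl]-3-methylpenta-2,4-dienenitrile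
Product: 15 (2E,4E)-5-[(1S,4S,6R)-4-hydroxy-2,2,6-trimethyl-7-oxabicyclo[4.1.0]heptan-1-yl]-3-methylpenta-2,4-dienal
Conditions: iBu2AlH (2.5 equiv), toluene, −78 °C; then wet SiO2, 0 °C
Reagents that add atoms: water, O
Why: Partial reduction of the nitrile by iBu2AlH to the N-aluminio imine and mild hydrolysis gives the aldehyde, low temperature and a neutral work-up protecting the allylic epoxide; no stereocenter changes.

Step 11
Reactants: 16 (R)-α-ionone; 17 diethyl (cyanomethyl)phosphonate
Product: 18 (2E,4E)-3-methyl-5-[(1R)-2,6,6-trimethylcyclohex-2-en-1-yl]penta-2,4-dienenitrile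
Conditions: NaH, THF, 0 °C to 25 °C
Reagents that add atoms: none
Why: Horner–Wadsworth–Emmons olefination of the methyl ketone with the cyanomethyl phosphonate anion gives the dienenitrile, of which the 9′E isomer is kept; the stabilized anion should not be basic enough to epimerize C6′.

Step 12
Reactants: 18 (2E,4E)-3-methyl-5-[(1R)-2,6,6-trimethylcyclohex-2-en-1-yl]penta-2,4-dienenitrile
Product: 19 (2E,4E)-3-methyl-5-[(1R)-2,6,6-trimethyl-4-oxocyclohex-2-en-1-yl]penta-2,4-dienenitrile
Conditions: tBuOOH (aq.), NaOCl (aq.), K2CO3, MeCN, 0 °C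
Reagents that add atoms: tert-butyl hydroperoxide, CC(C)(C)OO
Why: Radical allylic C–H oxidation (tert-butylperoxyl chain) converts the ring methylene C3′ next to C4′=C5′ into the enone carbonyl, as known for α-ionone derivatives, the hindered C6′–H and its configuration being expected to survive at 0 °C.

Step 13
Reactants: 19 (2E,4E)-3-methyl-5-[(1R)-2,6,6-trimethyl-4-oxocyclohex-2-en-1-yl]penta-2,4-dienenitrile
Product: 20 (2E,4E)-5-[(1R,4R)-4-hydroxy-2,6,6-trimethylcyclohex-2-en-1-yl]-3-methylpenta-2,4-dienenitrile (hydroxyl trans to the side chain)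
Conditions: LiBH(sBu)3 (1.1 equiv), THF, −78 °C
Reagents that add atoms: none
Why: 1,2-Reduction of the β,β-disubstituted enone by the bulky borohydride from the face opposite to the pseudo-axial methyl on C1′ (equatorial attack on the half-chair that carries the side chain pseudo-axially) should give the pseudo-axial (3′R) alcohol, trans to the C6′ substituent as in the target.

Step 14
Reactants: 20 (2E,4E)-5-[(1R,4R)-4-hydroxy-2,6,6-trimethylcyclohex-2-en-1-yl]-3-methylpenta-2,4-dienenitrile
Product: 21 (2E,4E)-5-[(1R,4R)-4-hydroxy-2,6,6-trimethylcyclohex-2-en-1-yl]-3-methylpenta-2,4-dienal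
Conditions: iBu2AlH (2.5 equiv), CH2Cl2, −78 °C; then wet SiO2, 0 °C
Reagents that add atoms: water, O
Why: Partial nitrile reduction by iBu2AlH and neutral hydrolysis of the imine give the aldehyde without ionising the allylic alcohol, so C3′ and C6′ keep their configuration.

Step 15
Reactants: 22 (2E,4E,6E)-2,7-dimethylocta-2,4,6-trienedial
Product: 23 (2E,4E,6E)-2,7-dimethylocta-2,4,6-triene-1,8-diol
Conditions: NaBH4, MeOH/THF, 0 °C
Reagents that add atoms: none
Why: Borohydride 1,2-reduction of both conjugated aldehydes gives the bis-allylic diol without touching the triene.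

Step 16
Reactants: 23 (2E,4E,6E)-2,7-dimethylocta-2,4,6-triene-1,8-diol
Product: 24 [(2E,4E,6E)-2,7-dimethylocta-2,4,6-triene-1,8-diyl]bis(triphenylphosphonium) dibromide
Conditions: Ph3P·HBr (2.1 equiv), MeOH, 25 °C
Reagents that add atoms: triphenylphosphine hydrobromide, [Br-].[PH+](c1ccccc1)(c1ccccc1)c1ccccc1
Why: Acid-mediated substitution of the allylic hydroxyls by triphenylphosphine (via the allyl cation, captured at the primary terminus) gives the bis-phosphonium salt with the thermodynamically preferred all-E triene.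

Step 17
Reactants: 21 (2E,4E)-5-[(1R,4R)-4-hydroxy-2,6,6-trimethylcyclohex-2-en-1-yl]-3-methylpenta-2,4-dienal; 24 [(2E,4E,6E)-2,7-dimethylocta-2,4,6-triene-1,8-diyl]bis(triphenylphosphonium) dibromide
Product: 25 [(2E,4E,6E,8E,10E,12E)-13-[(1R,4R)-4-hydroxy-2,6,6-trimethylcyclohex-2-en-1-yl]-2,7,11-trimethyltrideca-2,4,6,8,10,12-hexaen-1-yl]triphenylphosphonium bromide
Conditions: 24 (3 equiv), 1,2-epoxybutane, EtOH, 70 °C
Reagents that add atoms: none
Why: Wittig olefination under neutral conditions (1,2-epoxybutane traps HBr and forms the ylide reversibly), in which the threefold excess of 24 should limit the reaction to one phosphonium end and form C11′=C12′, Z isomers being equilibrated in step 18.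

Step 18
Reactants: 25 the C25 hydroxy phosphonium bromide; 15 (2E,4E)-5-[(1S,4S,6R)-4-hydroxy-2,2,6-trimethyl-7-oxabicyclo[4.1.0]heptan-1-yl]-3-methylpenta-2,4-dienal
Product: 26 (3S,5R,6S,3′R,6′R)-5,6-epoxy-5,6-dihydro-β,ε-carotene-3,3′-diol (all-E)
Conditions: 1,2-epoxybutane, EtOH, 70 °C; then heptane, 80 °C
Reagents that add atoms: none
Why: The second Wittig olefination forms C11=C12 under neutral conditions that spare the 5,6-epoxide and the allylic alcohol, and heating should isomerize the sterically hindered Z isomers to the all-E polyene; no stereocenter is affected.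

Step 19
Reactants: 26 (3S,5R,6S,3′R,6′R)-5,6-epoxy-5,6-dihydro-β,ε-carotene-3,3′-diol; 27 palmitoyl chloride
Product: 28 (3S,5R,6S,3′R,6′R)-5,6-epoxy-5,6-dihydro-β,ε-carotene-3,3′-diyl dipalmitate (target)
Conditions: 27 (2.5 equiv), pyridine, DMAP (cat.), CH2Cl2, 0 °C to 25 °C
Reagents that add atoms: none
Why: Nucleophile-catalysed acylation (DMAP/pyridine) of both secondary hydroxyls with palmitoyl chloride, the base buffering HCl so that the acid-labile 5,6-epoxide does not rearrange; the configuration at C3 and C3′ is retained.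

**Compound list**

1 | acetone | CC(C)=O | starting material
2 | trimethyl phosphonoacetate | COC(=O)CP(=O)(OC)OC | starting material
3 | methyl 2-(dimethoxyphosphoryl)-3-methylbut-2-enoate | COC(=O)C(=C(C)C)P(=O)(OC)OC | intermediate
4 | methyl 2-(dimethoxyphosphoryl)-3,3-dimethylbutanoate (racemic) | COC(=O)C(C(C)(C)C)P(=O)(OC)OC | intermediate
5 | but-3-yn-2-one | CC(=O)C#C | starting material
6 | methyl (5Z)-2-(dimethoxyphosphoryl)-3,3-dimethyl-7-oxooct-5-enoate (racemic, not isolated) | COC(=O)C(P(=O)(OC)OC)C(C)(C)C/C=C\C(C)=O | intermediate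
7 | methyl 2,6,6-trimethylcyclohexa-1,3-diene-1-carboxylate | COC(=O)C1=C(C)C=CCC1(C)C | intermediate
8 | methyl (1R,6S)-2,4,4-trimethyl-7-oxabicyclo[4.1.0]hept-2-ene-3-carboxylate | COC(=O)C1=C(C)[C@H]2O[C@H]2CC1(C)C | intermediate
9 | methyl (4R)-4-hydroxy-2,6,6-trimethylcyclohex-1-ene-1-carboxylate | O[C@H]1CC(C)(C)C(C(=O)OC)=C(C)C1 | intermediate
10 | (1R)-4-(hydroxymethyl)-3,5,5-trimethylcyclohex-3-en-1-ol | O[C@H]1CC(C)(C)C(CO)=C(C)C1 | intermediate
11 | (1R,4S,6R)-1-(hydroxymethyl)-2,2,6-trimethyl-7-oxabicyclo[4.1.0]heptan-4-ol | O[C@H]1CC(C)(C)[C@]2(CO)O[C@]2(C)C1 | intermediate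
12 | (1S,4S,6R)-4-hydroxy-2,2,6-trimethyl-7-oxabicyclo[4.1.0]heptane-1-carbaldehyde | O[C@H]1CC(C)(C)[C@]2(C=O)O[C@]2(C)C1 | intermediate
13 | diethyl [(2E)-3-cyano-2-methylprop-2-en-1-yl]phosphonate | CCOP(=O)(C/C(C)=C/C#N)OCC | starting material
14 | (2E,4E)-5-[(1S,4S,6R)-4-hydroxy-2,2,6-trimethyl-7-oxabicyclo[4.1.0]heptan-1-yl]-3-methylpenta-2,4-dienenitrile | O[C@H]1CC(C)(C)[C@]2(/C=C/C(C)=C/C#N)O[C@]2(C)C1 | intermediate
15 | (2E,4E)-5-[(1S,4S,6R)-4-hydroxy-2,2,6-trimethyl-7-oxabicyclo[4.1.0]heptan-1-yl]-3-methylpenta-2,4-dienal | O[C@H]1CC(C)(C)[C@]2(/C=C/C(C)=C/C=O)O[C@]2(C)C1 | intermediate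
16 | (R)-α-ionone, (3E)-4-[(1R)-2,6,6-trimethylcyclohex-2-en-1-yl]but-3-en-2-one | CC(=O)/C=C/[C@H]1C(C)=CCCC1(C)C | starting material
17 | diethyl (cyanomethyl)phosphonate | CCOP(=O)(CC#N)OCC | starting material
18 | (2E,4E)-3-methyl-5-[(1R)-2,6,6-trimethylcyclohex-2-en-1-yl]penta-2,4-dienenitrile | N#C/C=C(C)/C=C/[C@H]1C(C)=CCCC1(C)C | intermediate
19 | (2E,4E)-3-methyl-5-[(1R)-2,6,6-trimethyl-4-oxocyclohex-2-en-1-yl]penta-2,4-dienenitrile | N#C/C=C(C)/C=C/[C@H]1C(C)=CC(=O)CC1(C)C | intermediate
20 | (2E,4E)-5-[(1R,4R)-4-hydroxy-2,6,6-trimethylcyclohex-2-en-1-yl]-3-methylpenta-2,4-dienenitrile | N#C/C=C(C)/C=C/[C@H]1C(C)=C[C@H](O)CC1(C)C | intermediate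
21 | (2E,4E)-5-[(1R,4R)-4-hydroxy-2,6,6-trimethylcyclohex-2-en-1-yl]-3-methylpenta-2,4-dienal | O=C/C=C(C)/C=C/[C@H]1C(C)=C[C@H](O)CC1(C)C | intermediate
22 | (2E,4E,6E)-2,7-dimethylocta-2,4,6-trienedial | O=C/C(C)=C/C=C/C=C(C)/C=O | starting material
23 | (2E,4E,6E)-2,7-dimethylocta-2,4,6-triene-1,8-diol | OC/C(C)=C/C=C/C=C(C)/CO | intermediate
24 | [(2E,4E,6E)-2,7-dimethylocta-2,4,6-triene-1,8-diyl]bis(triphenylphosphonium) dibromide | [Br-].[Br-].C(/C(C)=C/C=C/C=C(C)/C[P+](c1ccccc1)(c1ccccc1)c1ccccc1)[P+](c1ccccc1)(c1ccccc1)c1ccccc1 | intermediate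
25 | [(2E,4E,6E,8E,10E,12E)-13-[(1R,4R)-4-hydroxy-2,6,6-trimethylcyclohex-2-en-1-yl]-2,7,11-trimethyltrideca-2,4,6,8,10,12-hexaen-1-yl]triphenylphosphonium bromide | c1ccccc1[P+](c1ccccc1)(c1ccccc1)C/C(C)=C/C=C/C=C(C)/C=C/C=C(C)/C=C/[C@H]2C(C)=C[C@H](O)CC2(C)C.[Br-] | intermediate
26 | (3S,5R,6S,3′R,6′R)-5,6-epoxy-5,6-dihydro-β,ε-carotene-3,3′-diol | O[C@H]1CC(C)(C)[C@]2(/C=C/C(C)=C/C=C/C(C)=C/C=C/C=C(C)/C=C/C=C(C)/C=C/[C@H]3C(C)=C[C@H](O)CC3(C)C)O[C@]2(C)C1 | intermediate
27 | palmitoyl chloride | CCCCCCCCCCCCCCCC(=O)Cl | starting material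
28 | (3S,5R,6S,3′R,6′R)-5,6-epoxy-5,6-dihydro-β,ε-carotene-3,3′-diyl dipalmitate | CCCCCCCCCCCCCCCC(=O)O[C@H]1CC(C)(C)[C@]2(/C=C/C(C)=C/C=C/C(C)=C/C=C/C=C(C)/C=C/C=C(C)/C=C/[C@H]3C(C)=C[C@H](OC(=O)CCCCCCCCCCCCCCC)CC3(C)C)O[C@]2(C)C1 | target

**Step count and risks**

Total step count: 19 steps. Longest linear sequence: 12 steps (steps 1 to 10, then 18 and 19).

The three steps most likely to fail:

Step 3 (the step that carries the new-method label). What may go wrong: hydrogen abstraction at C–H bonds other than the tert-butyl methyls, a second radical addition to the enone that has just formed, or build-up of the E enone, which cannot cyclize and would stall the olefination. Fallback with known chemistry, setting out from acetone 1 and coming back at 7: aldol self-condensation and dehydration of 1 (Ba(OH)2, then catalytic I2) gives mesityl oxide F1. Its BF3·OEt2-mediated Michael addition/aldol condensation with methyl acetoacetate gives methyl 2,6,6-trimethyl-4-oxocyclohex-2-ene-1-carboxylate F2, and Luche reduction (NaBH4, CeCl3·7H2O, MeOH) gives the allylic alcohol methyl 4-hydroxy-2,6,6-trimethylcyclohex-2-ene-1-carboxylate F3. Acid-catalysed 1,4-dehydration of F3 (p-TsOH, toluene, reflux) then gives the conjugated diene ester 7. This fallback forms the ring through other bonds than step 3 and is held only as a rescue.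

Step 4. What may go wrong: poor enantiofacial selectivity on this diene ester, or oxidative degradation or rearrangement of the allylic epoxide under the hypochlorite conditions. Fallback by resolution instead of asymmetric catalysis, setting out from 7 and coming back at 9: buffered peracid epoxidation (mCPBA, NaHCO3, CH2Cl2) of the electron-rich C3=C4 bond gives the racemic epoxide methyl 2,4,4-trimethyl-7-oxabicyclo[4.1.0]hept-2-ene-3-carboxylate F4. The palladium/formate hydrogenolysis of step 5 turns it into the racemic alcohol methyl 4-hydroxy-2,6,6-trimethylcyclohex-1-ene-1-carboxylate F5. Lipase-catalysed acetylation (Candida antarctica lipase B, vinyl acetate) should, by the usual size rule for secondary alcohols, acylate the R enantiomer to the acetate methyl (4R)-4-acetoxy-2,6,6-trimethylcyclohex-1-ene-1-carboxylate F6 and leave the alcohol methyl (4S)-4-hydroxy-2,6,6-trimethylcyclohex-1-ene-1-carboxylate F7, which is separated. Methanolysis of F6 (K2CO3, MeOH) gives 9.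

Step 17. What may go wrong: olefination at both ends of the bis-ylide, and poor separation of the mono-coupled phosphonium salt from the excess bis-salt. Fallback through neutral phosphonates, setting out from 23 and coming back at 26: PBr3 (Et2O, 0 °C) converts 23 into the dibromide (2E,4E,6E)-1,8-dibromo-2,7-dimethylocta-2,4,6-triene F8. An Arbuzov reaction with P(OEt)3 gives the bis-phosphonate tetraethyl [(2E,4E,6E)-2,7-dimethylocta-2,4,6-triene-1,8-diyl]bis(phosphonate) F9. Mono-deprotonation of excess F9 (KOtBu, THF) and Horner–Wadsworth–Emmons reaction with 21 gives the neutral C25 phosphonate diethyl [(2E,4E,6E,8E,10E,12E)-13-[(1R,4R)-4-hydroxy-2,6,6-trimethylcyclohex-2-en-1-yl]-2,7,11-trimethyltrideca-2,4,6,8,10,12-hexaen-1-yl]phosphonate F10, which can be purified by chromatography. A second Horner–Wadsworth–Emmons reaction of F10 with 15 (KOtBu, THF) gives 26.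

Further compounds

F1 | step 3 | mesityl oxide (4-methylpent-3-en-2-one) | CC(=O)C=C(C)C
F2 | step 3 | methyl 2,6,6-trimethyl-4-oxocyclohex-2-ene-1-carboxylate (racemic) | COC(=O)C1C(C)=CC(=O)CC1(C)C
F3 | step 3 | methyl 4-hydroxy-2,6,6-trimethylcyclohex-2-ene-1-carboxylate (racemic diastereomer mixture) | COC(=O)C1C(C)=CC(O)CC1(C)C
F4 | step 4 | methyl 2,4,4-trimethyl-7-oxabicyclo[4.1.0]hept-2-ene-3-carboxylate (racemic) | COC(=O)C1=C(C)C2OC2CC1(C)C
F5 | step 4 | methyl 4-hydroxy-2,6,6-trimethylcyclohex-1-ene-1-carboxylate (racemic) | COC(=O)C1=C(C)CC(O)CC1(C)C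
F6 | step 4 | methyl (4R)-4-acetoxy-2,6,6-trimethylcyclohex-1-ene-1-carboxylate | CC(=O)O[C@H]1CC(C)(C)C(C(=O)OC)=C(C)C1
F7 | step 4 | methyl (4S)-4-hydroxy-2,6,6-trimethylcyclohex-1-ene-1-carboxylate | O[C@@H]1CC(C)(C)C(C(=O)OC)=C(C)C1
F8 | step 17 | (2E,4E,6E)-1,8-dibromo-2,7-dimethylocta-2,4,6-triene | BrC/C(C)=C/C=C/C=C(C)/CBr
F9 | step 17 | tetraethyl [(2E,4E,6E)-2,7-dimethylocta-2,4,6-triene-1,8-diyl]bis(phosphonate) | CCOP(=O)(OCC)C/C(C)=C/C=C/C=C(C)/CP(=O)(OCC)OCC
F10 | step 17 | diethyl [(2E,4E,6E,8E,10E,12E)-13-[(1R,4R)-4-hydroxy-2,6,6-trimethylcyclohex-2-en-1-yl]-2,7,11-trimethyltrideca-2,4,6,8,10,12-hexaen-1-yl]phosphonate | CCOP(=O)(OCC)C/C(C)=C/C=C/C=C(C)/C=C/C=C(C)/C=C/[C@H]1C(C)=C[C@H](O)CC1(C)C
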